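**Retrosynthetic overview**

1. Feature: ketone C1 of the nine-carbon chain (C1 = ketone, C9 = benzylic carbon) sits between two equivalent free phenolic oxygens of ring A (C2'–OH and C6'–OH). Either can reach chain carbon C3, so C3 can be held temporarily as C2 of a 5-hydroxychroman-4-one (pyranone ring C).
2. Last disconnection: target ⇐ that chromanone, by base-induced opening of the C3–O bond, hydrogenation of C2=C3 and hydrogenolysis of the two ring B benzyl ethers in one flask.
3. Key disconnection: chromanone ⇐ 2,6-dihydroxyacetophenone (ring A, C1, C2) + 7-[3,4-bis(benzyloxy)phenyl]heptanal (C3–C9, ring B). An amine-mediated condensation forms C2–C3 and an oxa-Michael closure forms C3–O.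
4. Aldehyde ⇐ primary alcohol ⇐ B-alkyl Suzuki–Miyaura coupling of hydroborated hept-6-en-1-ol with 4-bromo-1,2-bis(benzyloxy)benzene (C9–ring B bond).
5. Ring order: rings A and B are bought; ring C is the only ring formed (step 3) and is opened again (step 4).

Key step: step 3

Remark: the target has no stereocentre; the one stereocentre the route creates (C2 of the chromanone) is formed as the racemate and is destroyed in the last step, so no stereocontrol is planned.

**Route**

Step 1
Reactants: 1 4-bromo-1,2-bis(benzyloxy)benzene; 2 hept-6-en-1-ol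
Product: 4 7-[3,4-bis(benzyloxy)phenyl]heptan-1-ol, via O-boryl alkylborane 3 (not isolated)
Conditions: 2 (1.15 equiv), 9-BBN (2.3 equiv), THF, 0 °C to rt; then 1, Pd(dppf)Cl2 (3 mol%), 3 M aq. NaOH, THF, 65 °C
Reagents that add atoms: none
Why: 9-BBN adds anti-Markovnikov to the terminal alkene (one further equivalent is consumed by the hydroxyl as its borinate), and the primary B-alkyl group is transferred to the arylpalladium bromide formed from 1 and zerovalent palladium in a B-alkyl Suzuki–Miyaura coupling, the wide bite angle of dppf favouring reductive elimination over β-hydride elimination while the benzyl ethers stay inert.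

Step 2
Reactants: 4 7-[3,4-bis(benzyloxy)phenyl]heptan-1-ol
Product: 5 7-[3,4-bis(benzyloxy)phenyl]heptanal
Conditions: Dess–Martin periodinane (1.2 equiv), CH2Cl2, 0 °C to rt
Reagents that add atoms: none
Why: Dess–Martin oxidation of a primary alcohol stops at the aldehyde under neutral, anhydrous conditions and touches neither the benzyl ethers nor the electron-rich arene.

Step 3
Reactants: 5 7-[3,4-bis(benzyloxy)phenyl]heptanal; 6 1-(2,6-dihydroxyphenyl)ethan-1-one (2,6-dihydroxyacetophenone)
Product: 11 2-{6-[3,4-bis(benzyloxy)phenyl]hexyl}-5-hydroxychroman-4-one (racemic), via iminium ion 7 (not isolated), via enamine 8 (not isolated), via Mannich adduct 9 (not isolated), via (E)-enone 10 (not isolated)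
Conditions: pyrrolidine (1.0 equiv), EtOH, 70 °C; 5 added over 6 h to 6 (1.5 equiv), then 70 °C, 12 h
Reagents that add atoms: none
Why: Pyrrolidine converts aldehyde 5 into iminium ion 7 and methyl ketone 6 into enamine 8; their Mannich-type union forms the C2–C3 bond and, after hydrolysis by the water released, β-amino ketone 9, from which E1cB loss of pyrrolidine gives (E)-enone 10. The ortho phenoxide of ring A then adds to C3 of the enone in a 6-endo-trig oxa-Michael closure that forms pyranone ring C and the temporary C3–O bond; this is the Kabbe chromanone synthesis, known for 2-hydroxyacetophenones with aliphatic aldehydes. The new stereocentre at C2 of the chromanone is formed without control (achiral amine, racemate) and is left so because step 4 destroys it. The selectivity needed is cross-condensation over self-aldol condensation of the enolisable aldehyde and over a second condensation at C3 of the chromanone; it is secured by adding 5 slowly to an excess of 6 and amine, since self-condensation is second order in aldehyde and the cross reaction first order, and by the ring closure, which is open only to the cross product and withdraws enone 10 from the reversible steps. The two phenols of 6 are equivalent, so either closes the same ring and the other remains as the chelated 5-OH, which makes protection of ring A unnecessary.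

Step 4
Reactants: 11 2-{6-[3,4-bis(benzyloxy)phenyl]hexyl}-5-hydroxychroman-4-one (racemic)
Product: 14 malabaricone C [9-(3,4-dihydroxyphenyl)-1-(2,6-dihydroxyphenyl)nonan-1-one], via dipotassium enone diolate 12 (not isolated), via dibenzyl ketone 13 (not isolated)
Conditions: H2 (3 bar), 10% Pd/C, KOH (5 equiv), degassed EtOH/THF, 45 °C; then AcOH to pH 5, H2 (1 bar), rt
Reagents that add atoms: none
Why: Proposed new method: in alcoholic KOH the chromanone (as its 5-phenoxide) is deprotonated at C3 and expels the ring oxygen as a phenoxide (E1cB retro-oxa-Michael) to give a small equilibrium share of the ring-opened enone as its dipotassium bis(phenoxide) 12, which is hydrogenated irreversibly at C2=C3 on palladium, so that the ring-closed form is drained and the stereocentre erased, the aryl ketone flanked by two ortho oxido groups is too electron-rich to be reduced, and acidification releases dibenzyl ketone 13, whose benzyl ethers are then cleaved by hydrogenolysis under conditions that keep the catechol away from base and air; the closest known reaction is the alkaline Pd-catalysed hydrogenation of flavanones (2-arylchroman-4-ones) to dihydrochalcones, here transferred to a 2-alkylchroman-4-one, whose opening is less favourable but is supported by the classical alkaline cleavage of 2-alkylchromanones, and ethanol with little water is chosen so that alkoxide addition to 12 stays reversible and retro-aldol cleavage is limited.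

**Compound list**

1 | 4-bromo-1,2-bis(benzyloxy)benzene | Brc1ccc(OCc2ccccc2)c(OCc2ccccc2)c1 | starting material
2 | hept-6-en-1-ol | OCCCCCC=C | starting material
3 | 9-{7-[(9-borabicyclo[3.3.1]nonan-9-yl)oxy]heptyl}-9-borabicyclo[3.3.1]nonane | C(CCCCCCOB1C2CCCC1CCC2)B1C2CCCC1CCC2 | intermediate (not isolated)
4 | 7-[3,4-bis(benzyloxy)phenyl]heptan-1-ol | OCCCCCCCc1ccc(OCc2ccccc2)c(OCc2ccccc2)c1 | intermediate
5 | 7-[3,4-bis(benzyloxy)phenyl]heptanal | O=CCCCCCCc1ccc(OCc2ccccc2)c(OCc2ccccc2)c1 | intermediate
6 | 1-(2,6-dihydroxyphenyl)ethan-1-one | CC(=O)c1c(O)cccc1O | starting material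
7 | 1-{7-[3,4-bis(benzyloxy)phenyl]heptylidene}pyrrolidin-1-ium | C(CCCCCCc1ccc(OCc2ccccc2)c(OCc2ccccc2)c1)=[N+]1CCCC1 | intermediate (not isolated)
8 | 2-[1-(pyrrolidin-1-yl)ethenyl]benzene-1,3-diol | C=C(N1CCCC1)c1c(O)cccc1O | intermediate (not isolated)
9 | 9-[3,4-bis(benzyloxy)phenyl]-1-(2,6-dihydroxyphenyl)-3-(pyrrolidin-1-yl)nonan-1-one (racemic) | O=C(CC(CCCCCCc1ccc(OCc2ccccc2)c(OCc2ccccc2)c1)N1CCCC1)c1c(O)cccc1O | intermediate (not isolated)
10 | (E)-9-[3,4-bis(benzyloxy)phenyl]-1-(2,6-dihydroxyphenyl)non-2-en-1-one | O=C(/C=C/CCCCCCc1ccc(OCc2ccccc2)c(OCc2ccccc2)c1)c1c(O)cccc1O | intermediate (not isolated)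
11 | 2-{6-[3,4-bis(benzyloxy)phenyl]hexyl}-5-hydroxychroman-4-one (racemic) | O=C1CC(CCCCCCc2ccc(OCc3ccccc3)c(OCc3ccccc3)c2)Oc2cccc(O)c21 | intermediate
12 | dipotassium 2-{(E)-9-[3,4-bis(benzyloxy)phenyl]non-2-enoyl}benzene-1,3-diolate | [K+].[K+].O=C(/C=C/CCCCCCc1ccc(OCc2ccccc2)c(OCc2ccccc2)c1)c1c([O-])cccc1[O-] | intermediate (not isolated)
13 | 9-[3,4-bis(benzyloxy)phenyl]-1-(2,6-dihydroxyphenyl)nonan-1-one | O=C(CCCCCCCCc1ccc(OCc2ccccc2)c(OCc2ccccc2)c1)c1c(O)cccc1O | intermediate (not isolated)
14 | malabaricone C, 9-(3,4-dihydroxyphenyl)-1-(2,6-dihydroxyphenyl)nonan-1-one | O=C(CCCCCCCCc1ccc(O)c(O)c1)c1c(O)cccc1O | target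

**Step count**

Total steps: 4. Longest linear sequence: 4 steps (2 → 4 → 5 → 11 → 14).

**Steps most likely to fail**

1. Step 4 (proposed new method). The ring opening of a 2-alkylchromanone may be too slow or too unfavourable, so that other processes win: hydroxide addition to the transient enone followed by retro-aldol cleavage back to 6 and 5, or slow reduction of the chromanone carbonyl before the ring opens.
Fallback (known chemistry, ring C is never formed): it sets out from 6, uses aldehyde 5, and returns to the route at 14. Compound 6 is benzylated twice (BnBr, K2CO3, DMF, 70 °C) to 1-[2,6-bis(benzyloxy)phenyl]ethan-1-one F1. LiN(iPr)2 in THF at −78 °C gives lithium 1-[2,6-bis(benzyloxy)phenyl]ethen-1-olate F2, which adds to 5 to give racemic 9-[3,4-bis(benzyloxy)phenyl]-1-[2,6-bis(benzyloxy)phenyl]-3-hydroxynonan-1-one F3. MsCl/Et3N (CH2Cl2, 0 °C) converts it into 9-[3,4-bis(benzyloxy)phenyl]-1-[2,6-bis(benzyloxy)phenyl]-1-oxononan-3-yl methanesulfonate F4, and DBU eliminates this to (E)-9-[3,4-bis(benzyloxy)phenyl]-1-[2,6-bis(benzyloxy)phenyl]non-2-en-1-one F5. Neutral hydrogenation (H2, 10% Pd/C, EtOAc/EtOH, rt) should saturate the alkene and remove all four benzyl groups to give 14.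

2. Step 3 (key step). Self-aldol condensation of the aldehyde through its own enamine may outrun the cross-condensation with the hindered, hydrogen-bonded and electron-rich ketone, or a second aldehyde may condense at C3 of the chromanone.
Fallback (the two bonds are made in separate, directed operations): it sets out from 6, uses 5, and returns at 11. LiN(SiMe3)2 (3.3 equiv, THF, −78 to −20 °C) converts 6 into trilithium 2-(1-oxidoethenyl)benzene-1,3-diolate F6. Addition of 5 at −78 °C forms C2–C3 by a directed aldol reaction in which the aldehyde meets only a preformed ketone enolate, giving racemic 9-[3,4-bis(benzyloxy)phenyl]-1-(2,6-dihydroxyphenyl)-3-hydroxynonan-1-one F7. An intramolecular Mitsunobu etherification (PPh3, DIAD, THF, 0 °C) then closes the C3–O bond to give 11; any enone 10 formed by elimination closes to 11 on brief treatment with Et3N.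

3. Step 1. Oxidative addition to the electron-rich aryl bromide may be slow, so that protodeboronation or β-hydride elimination of the alkylborane takes over, and the free hydroxyl may leave the hydroboration incomplete.
Fallback (sp–sp2 coupling in place of sp3–sp2 coupling): it sets out from 1 and returns at 4. Sonogashira coupling of 1 with hept-6-yn-1-ol (Pd(PPh3)2Cl2, CuI, Et3N, 70 °C) should give 7-[3,4-bis(benzyloxy)phenyl]hept-6-yn-1-ol F8. Hydrogenation of the alkyne over 10% Pd/C poisoned with 2,2'-bipyridyl (H2 1 bar, MeOH/EtOAc, rt), conditions under which phenolic benzyl ethers are retained, should then give 4.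

**Further compounds**

F1 | step 4 | 1-[2,6-bis(benzyloxy)phenyl]ethan-1-one | CC(=O)c1c(OCc2ccccc2)cccc1OCc1ccccc1
F2 | step 4 | lithium 1-[2,6-bis(benzyloxy)phenyl]ethen-1-olate | [Li+].C=C([O-])c1c(OCc2ccccc2)cccc1OCc1ccccc1
F3 | step 4 | 9-[3,4-bis(benzyloxy)phenyl]-1-[2,6-bis(benzyloxy)phenyl]-3-hydroxynonan-1-one (racemic) | O=C(CC(O)CCCCCCc1ccc(OCc2ccccc2)c(OCc2ccccc2)c1)c1c(OCc2ccccc2)cccc1OCc1ccccc1
F4 | step 4 | 9-[3,4-bis(benzyloxy)phenyl]-1-[2,6-bis(benzyloxy)phenyl]-1-oxononan-3-yl methanesulfonate (racemic) | O=C(CC(OS(C)(=O)=O)CCCCCCc1ccc(OCc2ccccc2)c(OCc2ccccc2)c1)c1c(OCc2ccccc2)cccc1OCc1ccccc1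
F5 | step 4 | (E)-9-[3,4-bis(benzyloxy)phenyl]-1-[2,6-bis(benzyloxy)phenyl]non-2-en-1-one | O=C(/C=C/CCCCCCc1ccc(OCc2ccccc2)c(OCc2ccccc2)c1)c1c(OCc2ccccc2)cccc1OCc1ccccc1
F6 | step 3 | trilithium 2-(1-oxidoethenyl)benzene-1,3-diolate | [Li+].[Li+].[Li+].C=C([O-])c1c([O-])cccc1[O-]
F7 | step 3 | 9-[3,4-bis(benzyloxy)phenyl]-1-(2,6-dihydroxyphenyl)-3-hydroxynonan-1-one (racemic) | O=C(CC(O)CCCCCCc1ccc(OCc2ccccc2)c(OCc2ccccc2)c1)c1c(O)cccc1O
F8 | step 1 | 7-[3,4-bis(benzyloxy)phenyl]hept-6-yn-1-ol | OCCCCCC#Cc1ccc(OCc2ccccc2)c(OCc2ccccc2)c1
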